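The ratio I carried through this flask was monomer in chains per pre-initiator charged, wanted at 15 h for a charge of 0.60 M free monomer and 46 mM pre-initiator.

| setting | oak | ash | birch | flask |
|---|---|---|---|---|
| free monomer | 0.60 M | 0.60 M | 0.30 M | 0.60 M |
| pre-initiator | 64 mM | 100 mM | 46 mM | 46 mM |
| remark | run made earlier | run made earlier | run made earlier |  |
| time |  |  |  | 15 h |

- oak (time / h: monomer in chains / %, free monomer / %): 2.00: 1.6, 100.0; 4.00: 1.5, 98.3; 6.00: 5.3, 95.2; 8.00: 7.5, 91.4; 10.0: 13.3, 88.6; 12.0: 16.5, 83.7; 15.0: 25.5, 74.1
- ash (time / h: monomer in chains / %, free monomer / %): 2.00: 1.6, 99.0; 4.00: 4.1, 97.1; 6.00: 6.7, 93.8; 8.00: 13.2, 87.7; 10.0: 19.0, 80.7; 12.0: 25.3, 74.1; 15.0: 37.1, 62.3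
- birch (time / h: monomer in chains / %, free monomer / %): 3.00: 0, 99.9; 6.00: 1.3, 97.6; 10.0: 6.2, 93.0; 12.0: 6.9, 91.2; 15.0: 13.0, 86.0

(standard deviation of a reading: 1 percentage point)

- whether the average number of monomer units in a chain (chains begun, living or dead) reaches 3.0 by 15 h (no / yes)
- average number of monomer units in a chain (chains begun, living or dead) at 15 h

- the average divides the monomer in chains by the number of chains begun, living and dead together
- the earlier runs do not show the number of chains; that part of a forecast is a guess

1. The main step first. I let free monomer enter chains and wrote L for the natural logarithm of free monomer charged over free monomer left. At 15 h, L per molar of pre-initiator read 4.68 M⁻¹ in oak and 4.73 M⁻¹ in ash, both at 0.60 M, so the two readings lay close. I took the ash value, so I reckoned L = 0.218 for the flask, which meant an estimated 19.6% reacted, or 0.117 M of monomer in chains. Dividing by the pre-initiator charged gave 2.55. This is the floor length f: monomer in chains over pre-initiator charged, the average if each pre-initiator begins one chain. It lay below the wanted 3.0.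

2. Then the slow start (induction period). I followed one pre-initiator to a fork: by 15 h it has begun a chain or it has not. With s the share that has, the length is f/s, so 3.0 needed s below 0.850. In ash, L grew 3.61 times from 8.00 h to 15.0 h, while the square of the time grew 3.52 times. So I read the rate in ash as still rising at 15.0 h, with chains still beginning there.

3. Then the rest. The average counts chains begun, living and dead together, so a dead chain stays in the count. The readings do not show s, so I guessed 0.5, which gave my own length of 5.10.

The forecast said yes, with a length of 8 (range 4 to 25), holding that “less than about 40–50% has been activated”. Its length stood above mine.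

The flask gave yes, with a length of 6.52 at 15 h, having passed 3.0 at 5.96 h.

    free monomer + living end → monomer in chains + living end, rate k1*[living end]*[free monomer] (k = 3.90 × 10⁻⁴ M⁻¹ s⁻¹)
    free monomer + initiator → living end + monomer in chains (k = 2.35 × 10⁻⁵ M⁻¹ s⁻¹)
    pre-initiator ⇌ initiator (K = 6.20, k = 1.03 × 10⁻⁴ s⁻¹)

At 15 h monomer in chains in the flask stood at 19.6% of the free monomer charged. Dividing f by the flask's length gave s = 0.391, against 0.319 from f and the forecast's 8. At 15 h the flask's living end stood at 0.0181 M, which was 0.393 of the pre-initiator charge.

The runs are simulated for substances that don't exist; noise was put on by code.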